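The route opens ring C at the three bonds around its carbonyl group. C4 carries no carbon substituent of its own. It is a one-carbon ketone bridge from C4a of ring A to C3, whose neighbour C2 bears ring B, and CO insertion can deliver such a bridge. One palladium-catalysed operation joins an ortho-iodophenol, CO and 4-ethynylanisole (C4a–C4, C4–C3). The phenol oxygen then closes O1–C2 to give the whole flavone skeleton. The precursor is a phloroglucinol whose free hydroxyl lies between iodine and prenyl, with the other two oxygens as MOM ethers, which fixes prenyl at C8. Iodine goes in before any alkene exists, prenyl arrives by Claisen rearrangement, and asymmetric CuH reduction sets (S)-C2.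

Key step: step 6

Assumption: the antipode of DTBM-SEGPHOS that sends hydride to the Re face of C2 is taken to be (S). Both antipodes are commercial, so the mirror-image ligand is used without other change if a pilot reduction shows the opposite sense. (MOM = methoxymethyl, prenyl = 3-methylbut-2-en-1-yl, flavonoid numbering.)

Step 1
Reactants: 1 phloroglucinol (benzene-1,3,5-triol)
Product: 2 3,5-bis(methoxymethoxy)phenol
Conditions: MOMCl (2.0 equiv), i-Pr2NEt (2.2 equiv), DMF, 0 °C → rt
Reagents that add atoms: chloromethyl methyl ether (MOMCl), COCCl
Why: Base-mediated O-alkylation (MOM acetal ether formation) carried out on the threefold-symmetric triol, so that no positional selectivity is needed and only the degree of protection has to be controlled, which two equivalents of MOMCl and chromatographic removal of under- and over-protected material should achieve.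

Step 2
Reactants: 2 3,5-bis(methoxymethoxy)phenol
Product: 3 2-iodo-3,5-bis(methoxymethoxy)phenol
Conditions: I2 (1.0 equiv), NaHCO3 (1.2 equiv), THF–H2O (1:1), 0 °C
Reagents that add atoms: iodine, II
Why: Electrophilic aromatic iodination of the phenoxide, run before any alkene is in the molecule so that iodoetherification cannot interfere; each of the two equivalent carbons ortho to the free oxygen is flanked by only one MOM ether and is less crowded than the para carbon wedged between two, the same ortho preference that bicarbonate-buffered I2 shows with resorcinols, and one equivalent of I2 at 0 °C limits a second iodination.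

Step 3
Reactants: 4 2-methylbut-3-en-2-ol
Product: 5 tert-butyl 2-methylbut-3-en-2-yl carbonate
Conditions: n-BuLi (1.05 equiv), THF, −78 → 0 °C; Boc2O (1.1 equiv), 0 °C → rt
Reagents that add atoms: di-tert-butyl dicarbonate (Boc2O), CC(C)(C)OC(=O)OC(=O)OC(C)(C)C
Why: Acylation of a lithium alkoxide (mixed carbonate formation), in which the tertiary alkoxide attacks a carbonyl carbon of Boc2O and expels tert-butyl carbonate, the standard way to activate a tertiary allylic alcohol for π-allyl chemistry.

Step 4
Reactants: 3 2-iodo-3,5-bis(methoxymethoxy)phenol; 5 tert-butyl 2-methylbut-3-en-2-yl carbonate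
Product: 6 2-iodo-1,5-bis(methoxymethoxy)-3-[(2-methylbut-3-en-2-yl)oxy]benzene
Conditions: Pd(PPh3)4 (3 mol %), THF, 0 °C, short reaction time; filtration through silica to remove palladium
Reagents that add atoms: none
Why: Tsuji–Trost allylic etherification, in which ionisation of the tertiary allylic carbonate by zerovalent palladium at 0 °C is much faster than insertion into an electron-rich C–I bond flanked by two oxygens (allylic etherification of ortho-iodinated resorcinol-type phenols is established), the released tert-butoxide deprotonates the phenol, and the phenoxide attacks the more substituted terminus of the 1,1-dimethylallyl complex under kinetic control to give the branched ether.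

Step 5
Reactants: 6 2-iodo-1,5-bis(methoxymethoxy)-3-[(2-methylbut-3-en-2-yl)oxy]benzene
Product: 8 2-iodo-3,5-bis(methoxymethoxy)-6-(3-methylbut-2-en-1-yl)phenol, via ortho-dienone 7 (not isolated)
Conditions: toluene (degassed), 110 °C, dark
Reagents that add atoms: none
Why: Aromatic Claisen rearrangement, whose [3,3] shift can end productively only at the single ortho carbon that bears hydrogen because the other is blocked by iodine, inverts the allyl unit so that the 1,1-dimethylallyl ether becomes a linear prenyl group, and after tautomerisation of 7 returns the hydroxyl exactly between iodine and prenyl.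

Step 6
Reactants: 8 2-iodo-3,5-bis(methoxymethoxy)-6-(3-methylbut-2-en-1-yl)phenol; 9 4-ethynylanisole; 10 carbon monoxide
Product: 13 5,7-bis(methoxymethoxy)-4'-methoxy-8-prenylflavone, via ynone 11 (not isolated), via enaminone 12 (not isolated)
Conditions: PdCl2(dppf) (5 mol %), 9 (1.5 equiv), CO (20 bar), Et2NH (solvent), 120 °C, autoclave, no copper salt
Reagents that add atoms: none
Why: Zerovalent palladium formed in situ from PdCl2(dppf) inserts into the C–I bond of 8, migratory insertion of CO gives the aroylpalladium iodide, and amine-assisted transfer of the alkynyl group of 9 followed by reductive elimination forges C4a–C4 and C4–C3 in ynone 11. The closest known reaction type is the carbonylative Sonogashira coupling of 2-iodophenols with terminal arylalkynes in a secondary amine, an established flavone synthesis. Ring C closes in the 6-endo mode: Et2NH adds to the distal alkyne carbon of 11 to give enaminone 12, whose β-carbon (the future C2) is then the only electrophilic site, and the phenol oxygen displaces the amine by addition–elimination to form O1–C2. No stereocentre is created. Three selectivities are needed: carbonylation over direct alkynylation (secured by CO pressure, the absence of copper and the ready migration of an electron-rich aryl group to CO), 6-endo over 5-exo closure (secured by the enaminone relay), and ring closure through the correct oxygen (secured by the substrate, because only the hydroxyl between iodine and prenyl is free while the other oxygen ortho to iodine is a MOM ether, so prenyl must end at C8). The prenyl alkene sits meta to the carbon–palladium bond and cannot reach it, and MOM ethers are inert to amine, CO and heat.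

Step 7
Reactants: 13 5,7-bis(methoxymethoxy)-4'-methoxy-8-prenylflavone
Product: 15 (2S)-5,7-bis(methoxymethoxy)-4'-methoxy-8-prenylflavanone, via silyl enol ether 14 (not isolated)
Conditions: Cu(OAc)2 (5 mol %), (S)-DTBM-SEGPHOS (5.5 mol %), (EtO)2MeSiH (3 equiv), toluene, 0 °C → rt, no alcohol additive; then aq NH4Cl, THF, 0 °C
Reagents that add atoms: none
Why: Copper hydride-catalysed asymmetric conjugate reduction (1,4-hydrosilylation), a reaction type established for the C2=C3 bond of 2-substituted chromones, in which the C2-symmetric bisphosphine on copper shields one face of the flat benzopyranone so that hydride reaches the Re face of C2 and sets (S), σ-bond metathesis with the silane traps the enolate as 14 before it can expel the aryloxide or be reduced further, the isolated trisubstituted prenyl alkene is not a substrate for CuH, and mild hydrolysis of 14 protonates the non-stereogenic C3.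

Step 8
Reactants: 15 (2S)-5,7-bis(methoxymethoxy)-4'-methoxy-8-prenylflavanone
Product: 16 (2S)-5,7-dihydroxy-4'-methoxy-8-prenylflavanone (CID45272659)
Conditions: HCl (1.25 M in MeOH), MeOH–THF, 0 °C → rt (≤35 °C)
Reagents that add atoms: none
Why: Acid-catalysed transacetalisation of the two aryl MOM acetals to dimethoxymethane, a standard unmasking in the prenylflavanone series, in which dilute anhydrous acid at or below 35 °C, stopped at full conversion, should be too mild for Markovnikov addition of the 7-hydroxyl to the prenyl alkene or for acid opening of the O1–C2 bond, so the (S) configuration set in step 7 is carried into 16 unchanged.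

Compound list
1 | phloroglucinol (benzene-1,3,5-triol) | Oc1cc(O)cc(O)c1 | starting material
2 | 3,5-bis(methoxymethoxy)phenol | COCOc1cc(O)cc(OCOC)c1 | intermediate
3 | 2-iodo-3,5-bis(methoxymethoxy)phenol | COCOc1cc(O)c(I)c(OCOC)c1 | intermediate
4 | 2-methylbut-3-en-2-ol | C=CC(C)(C)O | starting material
5 | tert-butyl 2-methylbut-3-en-2-yl carbonate | C=CC(C)(C)OC(=O)OC(C)(C)C | intermediate
6 | 2-iodo-1,5-bis(methoxymethoxy)-3-[(2-methylbut-3-en-2-yl)oxy]benzene | C=CC(C)(C)Oc1cc(OCOC)cc(OCOC)c1I | intermediate
7 | 2-iodo-3,5-bis(methoxymethoxy)-6-prenylcyclohexa-2,4-dien-1-one (racemic, transient, not isolated) | O=C1C(I)=C(OCOC)C=C(OCOC)C1CC=C(C)C | intermediate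
8 | 2-iodo-3,5-bis(methoxymethoxy)-6-(3-methylbut-2-en-1-yl)phenol | Oc1c(I)c(OCOC)cc(OCOC)c1CC=C(C)C | intermediate
9 | 4-ethynylanisole | C#Cc1ccc(OC)cc1 | starting material
10 | carbon monoxide | [C-]#[O+] | starting material
11 | 1-[2-hydroxy-4,6-bis(methoxymethoxy)-3-prenylphenyl]-3-(4-methoxyphenyl)prop-2-yn-1-one (not isolated) | COc1ccc(C#CC(=O)c2c(O)c(CC=C(C)C)c(OCOC)cc2OCOC)cc1 | intermediate
12 | 3-(diethylamino)-1-[2-hydroxy-4,6-bis(methoxymethoxy)-3-prenylphenyl]-3-(4-methoxyphenyl)prop-2-en-1-one (alkene geometry not defined, not isolated) | CCN(CC)C(=CC(=O)c1c(O)c(CC=C(C)C)c(OCOC)cc1OCOC)c1ccc(OC)cc1 | intermediate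
13 | 5,7-bis(methoxymethoxy)-4'-methoxy-8-prenylflavone | COc1ccc(-c2cc(=O)c3c(OCOC)cc(OCOC)c(CC=C(C)C)c3o2)cc1 | intermediate
14 | (2S)-4-[diethoxy(methyl)silyloxy]-2-(4-methoxyphenyl)-5,7-bis(methoxymethoxy)-8-prenyl-2H-chromene (not isolated) | COc1ccc([C@@H]2C=C(O[Si](C)(OCC)OCC)c3c(OCOC)cc(OCOC)c(CC=C(C)C)c3O2)cc1 | intermediate
15 | (2S)-5,7-bis(methoxymethoxy)-4'-methoxy-8-prenylflavanone | COc1ccc([C@@H]2CC(=O)c3c(OCOC)cc(OCOC)c(CC=C(C)C)c3O2)cc1 | intermediate
16 | (2S)-5,7-dihydroxy-4'-methoxy-8-prenylflavanone | COc1ccc([C@@H]2CC(=O)c3c(O)cc(O)c(CC=C(C)C)c3O2)cc1 | target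

Total step count: 8. Longest linear sequence: 7 steps (1, 2, 4, 5, 6, 7, 8, from phloroglucinol). Step 3 is a one-step side branch.

Steps most likely to fail

Step 6. Oxidative addition and CO uptake at a C–I bond flanked by two oxygen substituents may be slow. Alkynylation without CO uptake, capture of the aroylpalladium species by the amine, or 5-exo closure could then take over. The fallback sets out from 8 (and uses 9) and comes back at 13. It brings the C4 carbon in on the alkyne instead of as CO. Alkyne 9 is lithiated (n-BuLi, THF, −78 °C) and acylated with N-methoxy-N-methylcarbamoyl chloride to give N-methoxy-3-(4-methoxyphenyl)-N-methylprop-2-ynamide F1. Phenol 8 is deprotonated with MeMgCl, and its iodide is exchanged with i-PrMgCl·LiCl (THF, −20 → 0 °C). The arylmagnesium reagent is then acylated with F1 to give ynone 11, this time isolated. Et2NH in EtOH (rt → 50 °C) takes 11 through 12 to flavone 13.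

Step 7. Hydride transfer to the electron-rich vinylogous ester may be sluggish, or facial selectivity may be insufficient. The enolate may also expel the aryloxide before it is silylated, which opens ring C and erodes enantiomeric purity. The fallback sets out from 13 and comes back at 15, and it separates reduction from stereocontrol. Achiral conjugate reduction (Cu(OAc)2, 1,2-bis(diphenylphosphino)benzene, PMHS, t-BuOH, toluene) gives racemic 5,7-bis(methoxymethoxy)-4'-methoxy-8-prenylflavanone F2. The racemate is then resolved kinetically by Noyori–Ikariya transfer hydrogenation (Cp*RhCl[(R,R)-TsDPEN], HCO2H/Et3N, EtOAc, rt). This should reduce the (R)-ketone faster, to the cis alcohol (2R,4R)-2-(4-methoxyphenyl)-5,7-bis(methoxymethoxy)-8-prenylchroman-4-ol F3. The unreacted (S)-ketone 15 is separated by chromatography.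

Step 4. Zerovalent palladium may insert competitively into the C–I bond, or the branched ether may re-ionise and isomerise to the linear one. The fallback sets out from 3 and comes back at 6, and it builds the tertiary ether without π-allyl chemistry. Phenol 3 is O-alkylated with 3-chloro-3-methylbut-1-yne (CuCl2·2H2O cat., DBU, MeCN, 0 °C) to give 2-iodo-1,5-bis(methoxymethoxy)-3-[(2-methylbut-3-yn-2-yl)oxy]benzene F4. Its terminal alkyne is semi-hydrogenated (H2 1 atm, Pd/CaCO3 poisoned with Pb(OAc)2, quinoline, EtOAc, rt, stopped after one equivalent of H2) to ether 6.

Further compounds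
F1 | step 6 | N-methoxy-3-(4-methoxyphenyl)-N-methylprop-2-ynamide | CON(C)C(=O)C#Cc1ccc(OC)cc1
F2 | step 7 | racemic 5,7-bis(methoxymethoxy)-4'-methoxy-8-prenylflavanone | COc1ccc(C2CC(=O)c3c(OCOC)cc(OCOC)c(CC=C(C)C)c3O2)cc1
F3 | step 7 | (2R,4R)-2-(4-methoxyphenyl)-5,7-bis(methoxymethoxy)-8-prenylchroman-4-ol | COc1ccc([C@H]2C[C@@H](O)c3c(OCOC)cc(OCOC)c(CC=C(C)C)c3O2)cc1
F4 | step 4 | 2-iodo-1,5-bis(methoxymethoxy)-3-[(2-methylbut-3-yn-2-yl)oxy]benzene | C#CC(C)(C)Oc1cc(OCOC)cc(OCOC)c1I
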